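# Proposed synthesis of 5,2',5'-trihydroxy-6,7,8-trimethoxyflavone by carbene benzannulation of a 2-ethynylchromone

Numbering used throughout (structures in the compound list after the steps): 1 2,3,4-trimethoxybenzaldehyde; 2 bromo aldehyde; 3 aryl formate; 4 bromophenol; 5 symmetric resorcinol; 6 2,6-dihydroxyacetophenone; 7 mono-benzylated acetophenone; 8 silylpropynoic acid; 9 its acid chloride; 10 ynedione; 11 silylethynylchromone; 12 2-ethynylchromone; 13 (E)-bromovinylsilane; 14 Cr(CO)6; 15 vinyllithium; 16 acylchromate; 17 carbene complex; 18 arene–Cr(CO)3 complex; 19 aryl silyl ether; 20 phenol formed in the key step; 21 quinone; 22 target.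

## Analysis of the target

Compound 22 is a flavone: benzene ring A is fused to the 4-pyranone ring C (a 4H-chromen-4-one), and phenyl ring B is bonded through C1' to C2. Ring A carries a substituent on every carbon, with the C5 hydroxyl hydrogen-bonded to the C4 carbonyl and methoxy groups on C6, C7 and C8; ring B is a hydroquinone with hydroxyls on C2' and C5'. There is no stereocentre, so nothing has to be set or related; the problem is regiochemistry and telling six oxygen atoms apart. Three oxygens must end as free phenols and three as methyl ethers, so a global demethylation is excluded and each oxygen has to arrive already differentiated. The sensitive parts are the ring B hydroquinone (air oxidation to the quinone), the C5-hydroxy/C8-methoxy pair of ring A (a para-methoxyphenol that oxidants also attack) and C2 of the pyranone, where hydroxide or alkoxide can open ring C. A helpful feature is that the oxygen pattern of ring A is mirror-symmetric about the C4a–C7 axis, so a 2,6-dihydroxy-3,4,5-trimethoxyphenyl ketone gives the same chromone whichever hydroxyl closes ring C. The strategy rests on ring B: the oxygens on C2' and C5' are para to each other, C1' with the chromone is ortho to the C2' oxygen, and C3', C4' and C6' carry hydrogen. This is the pattern in which an alkenyl(alkoxy)carbene chromium complex, one of its carbonyl ligands and a terminal alkyne combine to a 4-alkoxyphenol (C5' from the carbene carbon, C2' from the carbonyl ligand, C1' and C6' from the alkyne, C3' and C4' from the alkenyl group).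

## Retrosynthetic reasoning

**22 from 21.** No skeletal bond is cut. The three phenols are revealed last, C2' and C5' from quinone 21 and C5 from its benzyl ether. The hydroquinone is the most air-sensitive part of 22 and should exist only at the end. A quinone and a benzyl ether both fall to one catalytic hydrogenation that leaves the three methyl ethers alone. The forward step must reduce the quinone and cleave the benzylic C–O bond without saturating C2=C3.

**21 from 20.** The C5' carbonyl of 21 is traced back to the methyl ether of phenol 20. The O–CH3 bond at C5' cannot be distinguished from those at C6, C7 and C8 by acid, but it is the only methoxy group para to a free phenol. A hypervalent-iodine oxidation therefore selects it. This is also why the C5 oxygen is benzylated from early on: a free C5 hydroxyl para to the C8 methoxy group would be oxidised in the same way.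

**20 from 12 and 17.** This is the key disconnection. Three bonds of ring B are cut, C5'–C6', C1'–C2' and C2'–C3', which takes the ring apart into alkyne 12 (C1', C6'), the carbene carbon and alkenyl group of 17 (C5', C4', C3') and one carbonyl ligand of 17 (C2'). Cutting here, and not at the C2–C1' biaryl-type bond, makes the two ring B oxygens appear differentiated as phenol and methyl ether. It also puts all carbon–carbon bond formation of ring B into one convergent step after rings A and C are complete. The forward reaction has to insert the terminal alkyne with its substituted carbon next to the carbonyl-derived carbon. A carbene complex with an unsubstituted vinyl group polymerises easily, so 17 carries a trans-β-trimethylsilyl group, which migrates to the C2' oxygen during aromatisation and is hydrolysed off in the work-up.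

**17 from 13 and 14.** The carbene carbon–vinyl bond and the O–methyl bond are cut. This is the classical assembly of an alkoxycarbene complex: a vinyl anion from bromide 13 adds to a carbonyl ligand of 14 and the acylchromate is O-methylated. The E geometry of 13 only serves to give a stable, well-defined complex; it disappears in ring B.

**12 from 11, and 11 from 7 and 9 (9 from 8).** Ring C is cut at O1–C2 and C2–C3. The acetyl group of 7 supplies C4 and C3, and acid chloride 9 supplies C2 together with both alkyne carbons, so the alkyne comes in at the right oxidation state and no later one-carbon homologation next to a base-sensitive pyranone is needed. The bulky silyl group on 9 shields the alkyne terminus against conjugate addition during acylation and cyclisation, and is removed from 11 by a fluoride source as the last operation before the key step. Acid chloride 9 is a routine activation of acid 8.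

**7 from 6, and 6 from 5.** The benzyl C–O bond and the aryl–acetyl bond are cut. Resorcinol 5 has a single ring C–H, between its two hydroxyls, so C-acetylation can give only 6. Because 6 is symmetric, benzylation of either hydroxyl gives the same compound 7, and the remaining, chelated hydroxyl is the one that will become O1. The differentiation of C5–O from the three methoxy groups is fixed here without any selectivity issue.

**5 from 4, 4 from 2, and 2 from 1.** The two C–OH bonds of 5 are cut in turn. One hydroxyl comes from the aryl bromide of 4 by palladium-catalysed hydroxylation. The other comes from the formyl group of 2 by peracid oxidation (via formate 3). The order matters: the formyl group of 1 is first used as a meta director, so bromination goes to C5 (para and ortho to methoxy groups), and only then is it turned into the phenol. Brominating after that conversion would send the halogen ortho to the new hydroxyl.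

## Alternatives that were turned down

**Alternative 1: acylquinone closure of ring C at O1–C8a.**
- Disconnection: the O1–C8a bond, with ring A taken back to a quinone.
- Forward key step: the hydroquinone diketone 1-(2,5-dihydroxy-3,4-dimethoxyphenyl)-3-[2,5-di(propan-2-yloxy)phenyl]propane-1,3-dione A2 would be oxidised with a mild metal-oxide oxidant to the acylquinone A3. The enol oxygen of its diketone then adds to the only unsubstituted quinone carbon, next to the acyl group (6-endo oxa-Michael), and tautomerisation gives the 5,8-dihydroxy-6,7-dimethoxyflavone A1.
- For it: ring B arrives intact with both oxygens protected; the closure is intramolecular and has one possible site; the C5 and C8 hydroxyls of A1 differ in acidity through chelation of C5–OH.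
- Against it: A1 is a 5,8-hydroquinone at least as oxidisable as A2, so redox exchange with A3 or the oxidant can carry it on to the flavone-5,8-quinone. An acylquinone with an enolisable diketone is also open to intermolecular Michael chemistry. Afterwards the C8 hydroxyl must be methylated selectively and two isopropyl ethers cleaved by a Lewis acid in the presence of three methyl ethers. A2 itself needs a ketone with two free phenols to be taken through a Claisen-type condensation.
- Comparison: on the key step alone Alternative 1 is simpler (one C–O bond, no organometallic reagent). The chosen strategy offers instead an oxygen differentiation that never depends on a selective alkylation or a selective Lewis-acid cleavage: benzyl against methyl on ring A from a symmetric precursor, and phenol against methyl ether on ring B from the benzannulation itself. Both need two operations after the key step.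

**Alternative 2: insertion of tetramethoxybenzyne into an arylpropiolic acid.**
- Disconnection: C8a–O1, C4a–C4 and O1–C2, so that ring C is formed from an aryne and an alkynoic acid.
- Forward key step: the aryne released by a fluoride source from 2,3,4,5-tetramethoxy-6-(trimethylsilyl)phenyl trifluoromethanesulfonate A5 would take up the carboxylate of 3-[2,5-di(propan-2-yloxy)phenyl]prop-2-ynoic acid A6. The aryl anion attacks the ester carbonyl, the acyl group shifts to carbon, and the ortho-acylphenoxide closes 6-endo onto the ynone to give the tetramethoxyflavone A4.
- For it: it is the most convergent plan, with three bonds and ring C in one operation; the aryne is symmetric, so there is no regiochemical question; ring B again arrives intact.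
- Against it: A5 is a hexasubstituted benzene whose preparation (halogenation, silylation, silyl migration and triflation of a tetramethoxyphenol) costs about as much as ring A in the chosen route. In A4 all four ring A oxygens are methyl ethers, so the C5 ether must be cleaved alone. Chelation to the C4 carbonyl favours it, but the neighbouring C6 methoxy group is the usual next casualty and the isopropyl ethers need the same Lewis acid, so the last step is a rate-controlled selective dealkylation on the final compound.
- Comparison: Alternative 2 is stronger in convergence and in step count after the key step (one against two). The chosen strategy offers a C5 oxygen that is differentiated from the first ring A step onward, and an endgame whose selectivity follows from functional-group type and not from rate differences between similar ethers.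

**Alternative 3: squarate ring expansion that builds ring A on a pyranone.**
- Disconnection: the C5–C4a bond, with ring A taken back to a four-membered ring.
- Forward key step: thermolysis of 4-{6-[2,5-bis(benzyloxy)phenyl]-4-oxo-4H-pyran-2-yl}-2,3,4-trimethoxycyclobut-2-en-1-one A8 would open the cyclobutenone to a dienylketene. A 6π electrocyclisation onto the pyranone C=C and tautomerisation then give the 5-hydroxy-6,7,8-trimethoxyflavone A7.
- For it: the ring A pattern, including the free C5 hydroxyl, comes directly from the squarate carbons without a symmetry argument or a protecting group at C5; the closure is a metal-free relative of the electrocyclisation in the chosen key step; only a hydrogenolysis remains afterwards.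
- Against it: A8 requires a metallated 6-aryl-4-pyranone to add 1,2 to a squaric ester. Such a nucleophile carries its own electrophilic carbonyl and Michael acceptor, and pyranones are easily opened by carbanions. The pyranone with a metallation handle must first be built linearly from the ring B ketone. The electrocyclisation has to engage an electron-poor, cross-conjugated C=C at high temperature.
- Comparison: Alternative 3 is stronger on ring A regiochemistry and on the final step. The chosen strategy builds rings A and C by classical condensations and confines the organometallic risk to one step on a simple terminal alkyne, whereas Alternative 3 carries such risk both in making A8 and in the ring expansion.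

Key step: step 10

Remark on the chemistry: a carbene complex with an unsubstituted vinyl group polymerises readily, so carbene 17 carries a trans-β-trimethylsilyl group as a traceless spectator; the same three bonds are formed, silicon ends on the C2' oxygen and is removed in the same step.

Remark on the chemistry: acid 8 and bromide 13 are taken as purchasable; 8 would otherwise be made from ethynyltri(propan-2-yl)silane by lithiation and carboxylation.

## Route

Step 1
Reactants: 1 2,3,4-trimethoxybenzaldehyde
Product: 2 5-bromo-2,3,4-trimethoxybenzaldehyde
Conditions: NBS (1.05 equiv), DMF, rt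
Reagents that add atoms: N-bromosuccinimide, O=C1CCC(=O)N1Br
Why: Electrophilic aromatic bromination; C5 is para to the C2 methoxy group, ortho to the C4 methoxy group and meta to the formyl group, whereas C6 is ortho to the deactivating aldehyde, so substitution should go to C5.

Step 2
Reactants: 2 5-bromo-2,3,4-trimethoxybenzaldehyde
Product: 4 5-bromo-2,3,4-trimethoxyphenol, via aryl formate 3 (not isolated)
Conditions: mCPBA (1.3 equiv), CH2Cl2, 0 °C to rt; then K2CO3 (cat.), MeOH, rt
Reagents that add atoms: 3-chloroperoxybenzoic acid, OOC(=O)c1cccc(Cl)c1
Why: Baeyer–Villiger (Dakin-type) oxidation; the aryl group with ortho and para methoxy donors migrates in the Criegee intermediate in preference to hydride, and methanol cleaves the resulting formate to the phenol.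

Step 3
Reactants: 4 5-bromo-2,3,4-trimethoxyphenol
Product: 5 4,5,6-trimethoxybenzene-1,3-diol
Conditions: Pd2(dba)3 (2 mol%), tBuXPhos (8 mol%), KOH (4 equiv), 1,4-dioxane/H2O (1:1), 100 °C, argon; then aq. HCl under argon
Reagents that add atoms: potassium hydroxide, [K+].[OH-]
Why: Palladium-catalysed C–O coupling of an aryl bromide with hydroxide; the bulky biaryl phosphine supports oxidative addition of the electron-rich bromide to zerovalent palladium and C–O reductive elimination from the arylpalladium hydroxide, and the mixture is acidified before exposure to air because the diol is easily oxidised in base.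

Step 4
Reactants: 5 4,5,6-trimethoxybenzene-1,3-diol
Product: 6 1-(2,6-dihydroxy-3,4,5-trimethoxyphenyl)ethan-1-one
Conditions: BF3·OEt2 (3 equiv), AcOH, 90 °C; then H2O/MeOH, 60 °C
Reagents that add atoms: acetic acid, CC(=O)O
Why: Friedel–Crafts C-acylation with acetic acid activated by BF3; the ring has a single C–H, flanked by both hydroxyls and para to a methoxy group, so only one C-acyl product is possible, and the boron chelate of the ortho-hydroxy ketone is hydrolysed in the aqueous stage.

Step 5
Reactants: 6 1-(2,6-dihydroxy-3,4,5-trimethoxyphenyl)ethan-1-one
Product: 7 1-[2-(benzyloxy)-6-hydroxy-3,4,5-trimethoxyphenyl]ethan-1-one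
Conditions: BnBr (1.0 equiv), K2CO3 (1.1 equiv), acetone, 56 °C
Reagents that add atoms: benzyl bromide, BrCc1ccccc1
Why: Williamson ether synthesis; the two hydroxyls are equivalent, and once one is benzylated the other is held in a hydrogen bond to the ketone and flanked by two substituents, so a second alkylation should be much slower.

Step 6
Reactants: 8 3-[tri(propan-2-yl)silyl]prop-2-ynoic acid
Product: 9 3-[tri(propan-2-yl)silyl]prop-2-ynoyl chloride
Conditions: (COCl)2 (1.2 equiv), DMF (cat.), CH2Cl2, 0 °C to rt; concentrate and use at once
Reagents that add atoms: oxalyl chloride, ClC(=O)C(=O)Cl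
Why: Standard acid chloride formation through the chloroiminium salt from DMF and oxalyl chloride; the silylated alkyne is inert under these conditions.

Step 7
Reactants: 7 1-[2-(benzyloxy)-6-hydroxy-3,4,5-trimethoxyphenyl]ethan-1-one; 9 3-[tri(propan-2-yl)silyl]prop-2-ynoyl chloride
Product: 11 5-(benzyloxy)-6,7,8-trimethoxy-2-{[tri(propan-2-yl)silyl]ethynyl}-4H-chromen-4-one, via ynedione 10 (not isolated)
Conditions: LiN(SiMe3)2 (3.2 equiv), THF, −78 °C; 9 (1.2 equiv), −78 to −20 °C; aq. HCl; then crude 10, H2SO4 (cat.), AcOH, 40 °C
Reagents that add atoms: none
Why: Baker–Venkataraman-type acylation of the phenoxide–enolate dianion (any aryl ester formed first rearranges under the excess base) gives the 1,3-diketone, and acid closes the phenol onto the ynone carbonyl as a hemiketal and dehydrates it to the chromone; the bulky silyl group blocks conjugate addition to the alkyne terminus, including the competing attack of the enol oxygen that would form a 4-pyranone.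

Step 8
Reactants: 11 5-(benzyloxy)-6,7,8-trimethoxy-2-{[tri(propan-2-yl)silyl]ethynyl}-4H-chromen-4-one
Product: 12 5-(benzyloxy)-2-ethynyl-6,7,8-trimethoxy-4H-chromen-4-one
Conditions: Bu4NF (1.1 equiv), AcOH (1.2 equiv), THF, −20 to 0 °C
Reagents that add atoms: none
Why: Fluoride-induced protodesilylation of an alkynylsilane; the departing acetylide is stabilised by conjugation with the chromone, so buffered fluoride at low temperature should suffice and spares the base-sensitive pyranone and the electrophilic enyne.

Step 9
Reactants: 13 [(E)-2-bromoethenyl](trimethyl)silane; 14 hexacarbonylchromium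
Product: 17 pentacarbonyl[(2E)-1-methoxy-3-(trimethylsilyl)prop-2-en-1-ylidene]chromium, via vinyllithium 15 (not isolated), via lithium acylchromate 16 (not isolated)
Conditions: 13, t-BuLi (2.0 equiv), Et2O, −78 °C; Cr(CO)6 (1.0 equiv), Et2O, −78 °C to rt; then Me3OBF4 (1.5 equiv), CH2Cl2, 0 °C; argon, dark
Reagents that add atoms: trimethyloxonium tetrafluoroborate, C[O+](C)C.F[B-](F)(F)F
Why: Classical alkoxycarbene synthesis: bromine–lithium exchange with retention of the E geometry, addition of the vinyllithium to a carbonyl ligand of Cr(CO)6 to give the acylchromate, and O-methylation by the hard oxonium salt; the β-silyl group suppresses the polymerisation that an unsubstituted vinyl complex undergoes.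

Step 10
Reactants: 12 5-(benzyloxy)-2-ethynyl-6,7,8-trimethoxy-4H-chromen-4-one; 17 pentacarbonyl[(2E)-1-methoxy-3-(trimethylsilyl)prop-2-en-1-ylidene]chromium
Product: 20 5-(benzyloxy)-2-(2-hydroxy-5-methoxyphenyl)-6,7,8-trimethoxy-4H-chromen-4-one, via tricarbonylchromium arene complex 18 (not isolated), via aryl trimethylsilyl ether 19 (not isolated)
Conditions: 17 (1.5 equiv), THF (0.05 M, degassed), 50 °C, argon; then air, daylight, rt; then 1 M HCl, THF/MeOH, rt
Reagents that add atoms: none
Why: On warming, 17 loses a cis carbonyl ligand and binds the triple bond of 12, which inserts into the chromium–carbene bond so that the carbene carbon (C5') joins the terminal alkyne carbon (C6') and the chromone-bearing carbon (C1') becomes the new carbene centre. Migration of a carbonyl ligand onto that centre forms the C1'–C2' bond and gives a chromium-bound dienylketene, and ring B closes by a 6π electrocyclisation of this all-carbon triene (ketene carbon C2' onto the silyl-bearing vinyl carbon C3'), a carbocyclic six-membered closure. The resulting cyclohexadienone aromatises by a 1,3-shift of silicon from C3' to the C2' oxygen, which leaves arene complex 18; air and light remove the Cr(CO)3 group to give 19, and dilute acid hydrolyses the aryl silyl ether to 20. The closest known reaction type is the Dötz benzannulation of alkenyl(alkoxy)carbene chromium complexes with terminal alkynes, including β-silylvinyl complexes used as stand-ins for the unsubstituted vinyl complex. No stereocentre is formed. The step needs regioselective insertion, and the terminal alkyne secures it: its large substituent ends next to the carbonyl-derived carbon, so the chromone sits on C1' beside the C2' oxygen and hydrogen on C6'. It also needs the phenol pathway to win over cyclobutenone or furan formation; an alkenyl complex in THF favours carbonyl insertion and electrocyclisation, and the C4 carbonyl of 12 is held trans to the alkyne across C2=C3 and cannot trap the carbene. Rings A and C are fully substituted and offer no other π-bond to the carbene complex, and the two ring B oxygens emerge differentiated, C5' as methyl ether and C2' as phenol.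

Step 11
Reactants: 20 5-(benzyloxy)-2-(2-hydroxy-5-methoxyphenyl)-6,7,8-trimethoxy-4H-chromen-4-one
Product: 21 2-[5-(benzyloxy)-6,7,8-trimethoxy-4-oxo-4H-chromen-2-yl]cyclohexa-2,5-diene-1,4-dione
Conditions: PhI(OAc)2 (1.1 equiv), MeCN/H2O (2:1), 0 °C
Reagents that add atoms: water, O
Why: Hypervalent-iodine oxidative demethylation of a para-methoxyphenol: the phenol exchanges onto iodine, water attacks C5' para to the phenol oxygen and the hemiketal loses methanol to give the quinone; ring A has no free phenol (C5 is benzylated), so its para-dioxygenated C5/C8 pair should not be oxidised.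

Step 12
Reactants: 21 2-[5-(benzyloxy)-6,7,8-trimethoxy-4-oxo-4H-chromen-2-yl]cyclohexa-2,5-diene-1,4-dione
Product: 22 2-(2,5-dihydroxyphenyl)-5-hydroxy-6,7,8-trimethoxy-4H-chromen-4-one
Conditions: H2 (1 atm), 10% Pd/C, EtOAc/MeOH (1:1), rt
Reagents that add atoms: none
Why: Catalytic hydrogenation reduces the quinone to the hydroquinone and hydrogenolyses the benzylic C–O bond at C5; the C2=C3 bond, part of a vinylogous ester conjugated with two arenes, should survive at 1 atm and room temperature, and no stereocentre is involved.

## Compound list

1 | 2,3,4-trimethoxybenzaldehyde | COc1ccc(C=O)c(OC)c1OC | starting material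
2 | 5-bromo-2,3,4-trimethoxybenzaldehyde | COc1c(Br)cc(C=O)c(OC)c1OC | intermediate
3 | 5-bromo-2,3,4-trimethoxyphenyl formate | COc1c(Br)cc(OC=O)c(OC)c1OC | intermediate
4 | 5-bromo-2,3,4-trimethoxyphenol | COc1c(Br)cc(O)c(OC)c1OC | intermediate
5 | 4,5,6-trimethoxybenzene-1,3-diol | COc1c(O)cc(O)c(OC)c1OC | intermediate
6 | 1-(2,6-dihydroxy-3,4,5-trimethoxyphenyl)ethan-1-one | COc1c(O)c(C(C)=O)c(O)c(OC)c1OC | intermediate
7 | 1-[2-(benzyloxy)-6-hydroxy-3,4,5-trimethoxyphenyl]ethan-1-one | COc1c(O)c(C(C)=O)c(OCc2ccccc2)c(OC)c1OC | intermediate
8 | 3-[tri(propan-2-yl)silyl]prop-2-ynoic acid | CC(C)[Si](C#CC(=O)O)(C(C)C)C(C)C | starting material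
9 | 3-[tri(propan-2-yl)silyl]prop-2-ynoyl chloride | CC(C)[Si](C#CC(=O)Cl)(C(C)C)C(C)C | intermediate
10 | 1-[2-(benzyloxy)-6-hydroxy-3,4,5-trimethoxyphenyl]-5-[tri(propan-2-yl)silyl]pent-4-yne-1,3-dione | COc1c(O)c(C(=O)CC(=O)C#C[Si](C(C)C)(C(C)C)C(C)C)c(OCc2ccccc2)c(OC)c1OC | intermediate
11 | 5-(benzyloxy)-6,7,8-trimethoxy-2-{[tri(propan-2-yl)silyl]ethynyl}-4H-chromen-4-one | COc1c(OC)c(OCc2ccccc2)c2c(=O)cc(C#C[Si](C(C)C)(C(C)C)C(C)C)oc2c1OC | intermediate
12 | 5-(benzyloxy)-2-ethynyl-6,7,8-trimethoxy-4H-chromen-4-one | C#Cc1cc(=O)c2c(OCc3ccccc3)c(OC)c(OC)c(OC)c2o1 | intermediate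
13 | [(E)-2-bromoethenyl](trimethyl)silane | C[Si](C)(C)/C=C/Br | starting material
14 | hexacarbonylchromium | O=C=[Cr](=C=O)(=C=O)(=C=O)(=C=O)=C=O | starting material
15 | [(E)-2-(trimethylsilyl)ethenyl]lithium | [Li]/C=C/[Si](C)(C)C | intermediate
16 | lithium pentacarbonyl[(2E)-1-oxido-3-(trimethylsilyl)prop-2-en-1-ylidene]chromate | [Li+].[O-]C(/C=C/[Si](C)(C)C)=[Cr](=C=O)(=C=O)(=C=O)(=C=O)=C=O | intermediate
17 | pentacarbonyl[(2E)-1-methoxy-3-(trimethylsilyl)prop-2-en-1-ylidene]chromium | COC(/C=C/[Si](C)(C)C)=[Cr](=C=O)(=C=O)(=C=O)(=C=O)=C=O | intermediate
18 | tricarbonylchromium complex of 19, chromium η6-bound to ring B | COc1ccc(O[Si](C)(C)C)c(-c2cc(=O)c3c(OCc4ccccc4)c(OC)c(OC)c(OC)c3o2)c1.O=C=[Cr](=C=O)=C=O | intermediate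
19 | 5-(benzyloxy)-6,7,8-trimethoxy-2-{5-methoxy-2-[(trimethylsilyl)oxy]phenyl}-4H-chromen-4-one | COc1ccc(O[Si](C)(C)C)c(-c2cc(=O)c3c(OCc4ccccc4)c(OC)c(OC)c(OC)c3o2)c1 | intermediate
20 | 5-(benzyloxy)-2-(2-hydroxy-5-methoxyphenyl)-6,7,8-trimethoxy-4H-chromen-4-one | COc1ccc(O)c(-c2cc(=O)c3c(OCc4ccccc4)c(OC)c(OC)c(OC)c3o2)c1 | intermediate
21 | 2-[5-(benzyloxy)-6,7,8-trimethoxy-4-oxo-4H-chromen-2-yl]cyclohexa-2,5-diene-1,4-dione | COc1c(OC)c(OCc2ccccc2)c2c(=O)cc(C3=CC(=O)C=CC3=O)oc2c1OC | intermediate
22 | 2-(2,5-dihydroxyphenyl)-5-hydroxy-6,7,8-trimethoxy-4H-chromen-4-one (5,2',5'-trihydroxy-6,7,8-trimethoxyflavone) | COc1c(OC)c(O)c2c(=O)cc(-c3cc(O)ccc3O)oc2c1OC | target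

## Step count and least certain steps

Total step count: 12. Longest linear sequence: 10 steps (steps 1, 2, 3, 4, 5, 7, 8, 10, 11, 12); steps 6 and 9 prepare the two side components.

**Step 10 (key step).**
- What may go wrong: the triple bond of 12 is conjugated with the pyranone and electron-poor, so insertion into the chromium–carbene bond may be slower than thermal decay of 17. The vinylketene may be diverted to a cyclobutenone. Migration of silicon to oxygen may compete poorly with a hydrogen shift, leaving silicon on C3'.
- Fallback: it sets out from acetophenone 7 and comes back at target 22, bringing ring B in intact by the classical diketone route. 2,5-Bis(benzyloxy)benzoyl chloride F1, made from purchased 2,5-bis(benzyloxy)benzoic acid and oxalyl chloride, would acylate the dianion of 7 (LiN(SiMe3)2, THF, −78 °C) to 1-[2-(benzyloxy)-6-hydroxy-3,4,5-trimethoxyphenyl]-3-[2,5-bis(benzyloxy)phenyl]propane-1,3-dione F2. Acid (H2SO4 cat., AcOH) would cyclise this to 5-(benzyloxy)-2-[2,5-bis(benzyloxy)phenyl]-6,7,8-trimethoxy-4H-chromen-4-one F3, and hydrogenolysis (H2, 10% Pd/C) of the three benzyl ethers would give 22.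

**Step 7.**
- What may go wrong: closure of the aryl-ketone enol oxygen onto the alkyne (6-endo) may compete with hemiketal formation and build a 4-pyranone in place of ring C. The benzyl ether could be lost in acid, or the acid chloride could be consumed by the amide base.
- Fallback: it sets out from 7 and comes back at alkyne 12, leaving out 11 and step 8; the alkyne is made by one-carbon homologation instead of being carried in. Claisen condensation of 7 with ethyl diethoxyacetate (NaH, THF) would give 1-[2-(benzyloxy)-6-hydroxy-3,4,5-trimethoxyphenyl]-4,4-diethoxybutane-1,3-dione F4. Acid would cyclise it to 5-(benzyloxy)-2-(diethoxymethyl)-6,7,8-trimethoxy-4H-chromen-4-one F5 and, with water, hydrolyse the acetal to 5-(benzyloxy)-6,7,8-trimethoxy-4-oxo-4H-chromene-2-carbaldehyde F6. Ohira–Bestmann alkynylation (dimethyl (1-diazo-2-oxopropyl)phosphonate, K2CO3, MeOH, 0 °C, short reaction time) would then give 12.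

**Step 3.**
- What may go wrong: C–O coupling of the substrate's or product's own phenoxide (diaryl ether formation), slow oxidative addition at the very electron-rich ring, and oxidative degradation of the diol in hot alkali.
- Fallback: it sets out from bromophenol 4 and comes back at resorcinol 5, replacing direct C–O coupling by borylation and oxidation. Miyaura borylation (bis(pinacolato)diboron, Pd(dppf)Cl2, KOAc, 1,4-dioxane, 90 °C) would give 2,3,4-trimethoxy-5-(4,4,5,5-tetramethyl-1,3,2-dioxaborolan-2-yl)phenol F7, and mild oxidation (NaBO3·4H2O, THF/H2O, rt) would give 5.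

**Step 9.**
- What may go wrong: protonation or isomerisation of the vinyl anion before it reaches Cr(CO)6, and decomposition of the alkenyl carbene complex during purification.
- Fallback: it sets out from Cr(CO)6 14 (with alkyne 12 as partner) and comes back at phenol 20, using the unsubstituted vinyl complex freshly made and in excess. Vinylmagnesium bromide (CH2=CHMgBr, THF) would add to 14 to give bromomagnesium pentacarbonyl(1-oxidoprop-2-en-1-ylidene)chromate F8, and Me3OBF4 would methylate it to pentacarbonyl(1-methoxyprop-2-en-1-ylidene)chromium F9. Used at once (2–3 equiv) with 12 under the conditions of step 10, F9 would give the tricarbonylchromium complex of 20 F10, which air and light would convert to 20 with no silyl group to remove.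

## Further compounds

F1 | step 10 | 2,5-bis(benzyloxy)benzoyl chloride | O=C(Cl)c1cc(OCc2ccccc2)ccc1OCc1ccccc1
F2 | step 10 | 1-[2-(benzyloxy)-6-hydroxy-3,4,5-trimethoxyphenyl]-3-[2,5-bis(benzyloxy)phenyl]propane-1,3-dione | COc1c(O)c(C(=O)CC(=O)c2cc(OCc3ccccc3)ccc2OCc2ccccc2)c(OCc2ccccc2)c(OC)c1OC
F3 | step 10 | 5-(benzyloxy)-2-[2,5-bis(benzyloxy)phenyl]-6,7,8-trimethoxy-4H-chromen-4-one | COc1c(OC)c(OCc2ccccc2)c2c(=O)cc(-c3cc(OCc4ccccc4)ccc3OCc3ccccc3)oc2c1OC
F4 | step 7 | 1-[2-(benzyloxy)-6-hydroxy-3,4,5-trimethoxyphenyl]-4,4-diethoxybutane-1,3-dione | CCOC(OCC)C(=O)CC(=O)c1c(O)c(OC)c(OC)c(OC)c1OCc1ccccc1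
F5 | step 7 | 5-(benzyloxy)-2-(diethoxymethyl)-6,7,8-trimethoxy-4H-chromen-4-one | CCOC(OCC)c1cc(=O)c2c(OCc3ccccc3)c(OC)c(OC)c(OC)c2o1
F6 | step 7 | 5-(benzyloxy)-6,7,8-trimethoxy-4-oxo-4H-chromene-2-carbaldehyde | O=Cc1cc(=O)c2c(OCc3ccccc3)c(OC)c(OC)c(OC)c2o1
F7 | step 3 | 2,3,4-trimethoxy-5-(4,4,5,5-tetramethyl-1,3,2-dioxaborolan-2-yl)phenol | COc1c(B2OC(C)(C)C(C)(C)O2)cc(O)c(OC)c1OC
F8 | step 9 | bromomagnesium pentacarbonyl(1-oxidoprop-2-en-1-ylidene)chromate | [Mg+2].[Br-].[O-]C(C=C)=[Cr](=C=O)(=C=O)(=C=O)(=C=O)=C=O
F9 | step 9 | pentacarbonyl(1-methoxyprop-2-en-1-ylidene)chromium | COC(C=C)=[Cr](=C=O)(=C=O)(=C=O)(=C=O)=C=O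
F10 | step 9 | tricarbonylchromium complex of 20, chromium η6-bound to ring B | COc1ccc(O)c(-c2cc(=O)c3c(OCc4ccccc4)c(OC)c(OC)c(OC)c3o2)c1.O=C=[Cr](=C=O)=C=O
A1 | alternative 1 | 2-[2,5-di(propan-2-yloxy)phenyl]-5,8-dihydroxy-6,7-dimethoxy-4H-chromen-4-one | COc1c(OC)c(O)c2c(=O)cc(-c3cc(OC(C)C)ccc3OC(C)C)oc2c1O
A2 | alternative 1 | 1-(2,5-dihydroxy-3,4-dimethoxyphenyl)-3-[2,5-di(propan-2-yloxy)phenyl]propane-1,3-dione | COc1c(O)cc(C(=O)CC(=O)c2cc(OC(C)C)ccc2OC(C)C)c(O)c1OC
A3 | alternative 1 | 1-(4,5-dimethoxy-3,6-dioxocyclohexa-1,4-dien-1-yl)-3-[2,5-di(propan-2-yloxy)phenyl]propane-1,3-dione | COC1=C(OC)C(=O)C(C(=O)CC(=O)c2cc(OC(C)C)ccc2OC(C)C)=CC1=O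
A4 | alternative 2 | 2-[2,5-di(propan-2-yloxy)phenyl]-5,6,7,8-tetramethoxy-4H-chromen-4-one | COc1c(OC)c(OC)c2c(=O)cc(-c3cc(OC(C)C)ccc3OC(C)C)oc2c1OC
A5 | alternative 2 | 2,3,4,5-tetramethoxy-6-(trimethylsilyl)phenyl trifluoromethanesulfonate | COc1c(OC)c(OC)c([Si](C)(C)C)c(OS(=O)(=O)C(F)(F)F)c1OC
A6 | alternative 2 | 3-[2,5-di(propan-2-yloxy)phenyl]prop-2-ynoic acid | CC(C)Oc1ccc(OC(C)C)c(C#CC(=O)O)c1
A7 | alternative 3 | 2-[2,5-bis(benzyloxy)phenyl]-5-hydroxy-6,7,8-trimethoxy-4H-chromen-4-one | COc1c(OC)c(O)c2c(=O)cc(-c3cc(OCc4ccccc4)ccc3OCc3ccccc3)oc2c1OC
A8 | alternative 3 | 4-{6-[2,5-bis(benzyloxy)phenyl]-4-oxo-4H-pyran-2-yl}-2,3,4-trimethoxycyclobut-2-en-1-one | COC1=C(OC)C(OC)(c2cc(=O)cc(-c3cc(OCc4ccccc4)ccc3OCc3ccccc3)o2)C1=O
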